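I choose to follow south by one ratio of two rates rather than by the clock.

common to all: time 15 min

| flask | starting material | partner | remark | temperature |
|---|---|---|---|---|
| north-east | 21 mM | 42.0 mM | everything together at the start at 30 °C, warmed to 50 °C at 10 min |  |
| north-west | 21 mM | 42.0 mM (fed, over 10 min) | all else is in the flask from the start; the feed brings no volume worth counting | 50 °C |
| north | 21 mM (fed, over 10 min) | 42.0 mM | the addition at 30 °C, then warmed to 50 °C; the feed brings no volume worth counting |  |
| south | 21 mM | 42.0 mM | everything together at the start | 50 °C |
| south-west | 21 mM | 42.0 mM (in portions, 5, over 10 min) | first portion at the start, last at 10 min | 50 °C |

- the best flask by amount of bis adduct, in percent of the starting material charged; "all alike" if 1.5 percentage points covers them all (north-east / north-west / north / south / south-west / all alike)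
- amount of bis adduct at the end, in percent of the starting material charged, north-east
- amount of bis adduct at the end, in percent of the starting material charged, north-west
- amount of bis adduct at the end, in percent of the starting material charged, north
- amount of bis adduct at the end, in percent of the starting material charged, south
- amount of bis adduct at the end, in percent of the starting material charged, south-west

- amounts and yields of released group count crystals too
- given per volume of solution although it is solid: crystals
- all constants are for 50 °C and move with temperature by the activation energies and enthalpies

    bis adduct ⇌ isomer of the product (K1 = 1.35, k1 = 0.00229 /s, Ea1 = 92.0 kJ/mol, ΔH1 = −7.00 kJ/mol)
    crystals ⇌ released group, rate k2*(cs2 - [released group]) while solid is left; crystals form when [released group] > cs2 (cs2 = 19 mM, k2 = 0.0598 /s)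
    partner + bis adduct → triple product + released group (k3 = 0.00124 /M/s, Ea3 = 70.0 kJ/mol)
    starting material + partner → single product + released group (k4 = 0.0498 /M/s, Ea4 = 72.0 kJ/mol)
    partner + single product → bis adduct + released group (k5 = 0.0872 /M/s, Ea5 = 65.0 kJ/mol)
    (constants at 50 °C)

The bench rule of thumb says that when the second addition is quicker than the first, as here with 0.0872 /M/s against 0.0498 /M/s, the single product stays small and what leaves the starting material comes through as bis adduct. The first and second additions both carry the partner's concentration as a factor, so in their quotient partner and time drop out. What remains is the passing ratio (the selectivity factor), which is the rate constant of the second addition over that of the first, 1.75.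

With this ratio, at one temperature and with the starting material all in from the start and no single product there yet, the single product as a fraction of the charge is the fraction of starting material left, minus that fraction raised to the ratio, all divided by the ratio less one. The rule of thumb stops working here: at this ratio the peak of single product stands at 27.1% of the charge, reached with 47.4% of the starting material left.

For south I need one timed step, and I guess the partner at 0.7 of its charge on average, which leaves 26.8% of the starting material at 15 min. The ratio then gives 22.4% single product, so 50.8% has passed beyond it. I drop the third addition, whose half-life on bis adduct of 3.7 h is longer than the time. The relaxation half-life of 2.90 min is shorter than the time, so I split the passed material by the equilibrium constant and commit to 21.6% bis adduct in south.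

The forecast gives 16.2% for north-east, 21.5% for north-west, 14.5% for north, 26.2% for south and 21.4% for south-west, names south as best, and holds that “the flask with the most partner at 50 °C for the longest makes the most bis adduct”, so for south it stands above my figure.

The simulation gives 16.5%, 21.3%, 14.5%, 26.1% and 21.0% in that order, with south best. At 15.0 min south holds 29.7% starting material, which through the ratio means 23.7% single product, and south shows 23.7%. My split parts from south: there isomer over bis adduct stands at 0.772, not 1.35. South is not at rest: at 150 min its bis adduct has gained 12 percentage points to reach 38.3%, its isomer stands at 51.5% and its crystals at 21.0 mM, while north shows 38.2% bis adduct at that time.

In the neighbour flask, south with 17 mM of partner, the ratio is unchanged, and 61.8% starting material left gives 25.0% single product. The flask shows 25.0%, with 7.75% bis adduct and 5.43% isomer.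

(Its constants come from no measurement; the result is computed.)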